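Ring C, a dienone with a hydroperoxide at C8 para to the C12 carbonyl, is a para-alkylphenol that has taken up singlet oxygen. The phenol is assembled by an intramolecular furan Diels–Alder reaction that exploits this 1,4-relationship of C12–O and C8, which is that of the two α-carbons of a furan: a 2-alkyl-3-bromofuran (C8, C14, C13, C12) and a tethered alkynoic acid (C9, C11) form C8–C9 and C11–C12 in one operation, closing rings B and C; the oxygen bridge opens to the C12 phenol and the activating carboxyl group on C11 is expelled. The acyclic precursor carries both stereocentres (C5, C10) in the tether and comes from fragmentation of a cyclohexanone.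

Key step: step 11

Numbering used throughout (parent diterpenoid convention): ring B = C5, C6, C7, C8, C9, C10; ring C = C8, C9, C11, C12, C13, C14. C12 is the ring carbonyl carbon, C11 the ring CH next to it, C9 the ring-fusion alkene carbon, C8 the hydroperoxide carbon, C14 the vinyl-bearing carbon, C13 the methyl-bearing ring carbon, C10 the quaternary carbon with the ester chain, C5 the isopropenyl-bearing carbon.

Remark: the sense of induction of the ligand in step 1 is assumed to be selectable by choice of ligand enantiomer; the target has the 5R,8R,10R configuration in this numbering.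

Step 1
Reactants: 1 2-methylcyclohex-2-en-1-one
Product: 3 trimethyl{[(3R)-2-methyl-3-(prop-1-en-2-yl)cyclohex-1-en-1-yl]oxy}silane, via bromomagnesium enolate 2 (not isolated)
Conditions: isopropenylmagnesium bromide, Cu(OTf)2 (3 mol%), BINOL-derived bis(1-phenylethyl)amine phosphoramidite (6 mol%, enantiomer chosen for the 3R series), Et2O, −30 °C; then TMSCl, Et3N, DMPU, −30 → 0 °C
Reagents that add atoms: isopropenylmagnesium bromide, C=C(C)[Mg]Br; chlorotrimethylsilane, C[Si](C)(C)Cl
Why: Copper-catalysed asymmetric conjugate addition, in which the chiral copper–phosphoramidite complex selects the enone face at the β-carbon and so sets the isopropenyl-bearing stereocentre (C5), while silylation fixes the enolate regiochemistry for step 2.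

Step 2
Reactants: 3 trimethyl{[(3R)-2-methyl-3-(prop-1-en-2-yl)cyclohex-1-en-1-yl]oxy}silane
Product: 5 methyl 3-[(1R,6R)-1-methyl-2-oxo-6-(prop-1-en-2-yl)cyclohexyl]propanoate, via lithium enolate 4 (not isolated)
Conditions: MeLi, THF, 0 °C; then methyl acrylate, −78 °C; then 1 M HCl
Reagents that add atoms: methyl acrylate, C=CC(=O)OC
Why: Michael addition of the regiodefined lithium enolate (released by Si–O cleavage) to the acrylate, which should enter anti to the adjacent isopropenyl group and so create the quaternary centre C10 with the ester chain trans to isopropenyl.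

Step 3
Reactants: 5 methyl 3-[(1R,6R)-1-methyl-2-oxo-6-(prop-1-en-2-yl)cyclohexyl]propanoate
Product: 6 methyl 3-[(1R,6R)-1-methyl-2-oxo-6-(prop-1-en-2-yl)cyclohex-3-en-1-yl]propanoate
Conditions: IBX, 4-methoxypyridine N-oxide, DMSO, 25 °C
Reagents that add atoms: none
Why: IBX dehydrogenation of a ketone to its enone, regiochemically unambiguous because the quaternary carbon leaves only one enolisable side, with no stereocentre touched.

Step 4
Reactants: 6 methyl 3-[(1R,6R)-1-methyl-2-oxo-6-(prop-1-en-2-yl)cyclohex-3-en-1-yl]propanoate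
Product: 7 methyl 3-[(1S,3R,4R,6S)-3-methyl-2-oxo-4-(prop-1-en-2-yl)-7-oxabicyclo[4.1.0]heptan-3-yl]propanoate (epoxide trans to the isopropenyl group)
Conditions: t-BuOOH, DBU, CH2Cl2, 0 → 25 °C
Reagents that add atoms: tert-butyl hydroperoxide, CC(C)(C)OO
Why: Weitz–Scheffer nucleophilic epoxidation of the enone, expected to occur anti to the isopropenyl group as in the epoxidation of carvone; the configuration of the epoxide carbons is erased in step 5, so the other diastereomer would serve equally.

Step 5
Reactants: 7 methyl 3-[(1S,3R,4R,6S)-3-methyl-2-oxo-4-(prop-1-en-2-yl)-7-oxabicyclo[4.1.0]heptan-3-yl]propanoate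
Product: 9 methyl (4R,5R)-4-ethynyl-7-hydroxy-4-methyl-5-(prop-1-en-2-yl)heptanoate, via alkynal 8 (not isolated)
Conditions: TsNHNH2, AcOH/CH2Cl2, −20 → 25 °C; then NaHCO3, NaBH4, MeOH, 0 °C
Reagents that add atoms: none
Why: Eschenmoser–Tanabe fragmentation of the epoxy ketone tosylhydrazone should open the ring to a terminal alkyne on the quaternary carbon and an aldehyde, which NaBH4 reduces in the same flask before it can condense; both stereocentres are spectators.

Step 6
Reactants: 9 methyl (4R,5R)-4-ethynyl-7-hydroxy-4-methyl-5-(prop-1-en-2-yl)heptanoate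
Product: 10 methyl (4R,5R)-4-ethynyl-7-iodo-4-methyl-5-(prop-1-en-2-yl)heptanoate
Conditions: I2, PPh3, imidazole, CH2Cl2, 0 °C
Reagents that add atoms: iodine, II
Why: Appel-type iodination of the primary alcohol by SN2 displacement of the phosphonium-activated oxygen, neutral enough for ester, alkyne and alkene.

Step 7
Reactants: 11 3,4-dibromofuran
Product: 13 3-bromo-4-methylfuran, via 3-bromo-4-lithiofuran 12 (not isolated)
Conditions: n-BuLi, Et2O, −78 °C; then MeI, −78 → −30 °C
Reagents that add atoms: iodomethane, CI
Why: Bromine–lithium exchange at one of the two equivalent C–Br bonds followed by methylation of the 3-furyllithium, kept cold so that it does not isomerise to the α-lithio species.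

Step 8
Reactants: 13 3-bromo-4-methylfuran
Product: 15 3-bromo-2-iodo-4-methylfuran, via 2-lithiofuran 14 (not isolated)
Conditions: LiN(i-Pr)2, THF, −78 °C; then I2
Reagents that add atoms: iodine, II
Why: Directed ortho-lithiation, in which the amide base should remove the α-proton next to bromine (the more acidic of the two α-hydrogens), followed by iodine quench.

Step 9
Reactants: 10 methyl (4R,5R)-4-ethynyl-7-iodo-4-methyl-5-(prop-1-en-2-yl)heptanoate; 15 3-bromo-2-iodo-4-methylfuran
Product: 17 methyl (4R,5R)-7-(3-bromo-4-methylfuran-2-yl)-4-ethynyl-4-methyl-5-(prop-1-en-2-yl)heptanoate, via alkylzinc iodide 16 (not isolated)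
Conditions: Zn dust, LiCl, THF, 40 °C; then 15, PdCl2(dppf) (3 mol%), THF, 25 °C
Reagents that add atoms: none
Why: Negishi coupling, in which zinc inserts into the primary C–I bond without touching ester or alkyne and zerovalent palladium should add oxidatively to the furan α C–I bond much faster than to the β C–Br bond.

Step 10
Reactants: 17 methyl (4R,5R)-7-(3-bromo-4-methylfuran-2-yl)-4-ethynyl-4-methyl-5-(prop-1-en-2-yl)heptanoate
Product: 18 (4R)-4-[(3R)-1-(3-bromo-4-methylfuran-2-yl)-4-methylpent-4-en-3-yl]-7-methoxy-4-methyl-7-oxohept-2-ynoic acid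
Conditions: CO2 (1 atm), CuCl (5 mol%), TMEDA, K2CO3, DMF, 25 °C; then 1 M HCl
Reagents that add atoms: carbon dioxide, O=C=O
Why: Copper-catalysed carboxylation of the terminal alkyne through its copper acetylide, mild enough for the methyl ester and the bromofuran; the new carboxyl group on C11 activates the alkyne as a dienophile.

Step 11
Reactants: 18 (4R)-4-[(3R)-1-(3-bromo-4-methylfuran-2-yl)-4-methylpent-4-en-3-yl]-7-methoxy-4-methyl-7-oxohept-2-ynoic acid
Product: 21 methyl 3-[(1R,2R)-5-bromo-7-hydroxy-1,6-dimethyl-2-(prop-1-en-2-yl)-1,2,3,4-tetrahydronaphthalen-1-yl]propanoate, via oxa-bridged cycloadduct 19 (not isolated), via salicylic acid 20 (not isolated)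
Conditions: PhMe, 100 °C; then Ag2CO3 (10 mol%), AcOH (5 mol%), DMSO, 120 °C
Reagents that add atoms: none
Why: A normal-demand intramolecular Diels–Alder reaction of the furan with the alkynoic acid joins the tether-bearing furan α-carbon C8 to the alkyne β-carbon C9 and the unsubstituted α-carbon C12 to the carboxyl-bearing C11, giving the 7-oxanorbornadiene 19. Ring B closes through the four-carbon tether (C7–C6–C5–C10) as a six-membered ring fused to the new six-membered ring C, and the tether length excludes the reversed regiochemistry. The C8–O bridge bond should then ionise to the tertiary, doubly allylic cation, and loss of the C12 proton aromatises ring C, so that the furan oxygen ends as the C12 phenol of 20 and the closure formally delivers the C11–C12 bond of the arene. The closest known reaction type is the furan–alkynoate cycloaddition/aromatisation route to phenols, and the 3-bromo substituent should make the cycloaddition faster and less reversible. The 2-hydroxy-6-alkylbenzoic acid 20 is then protodecarboxylated under silver catalysis, as is known for ortho-substituted benzoic acids, so the activating group leaves no trace. The two bridgehead stereocentres are transient and C5/C10 are untouched; the selectivity needed is bridge opening in preference to retro-cycloaddition with loss of the bromoalkyne, which the acidic substrate at 100 °C should secure.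

Step 12
Reactants: 21 methyl 3-[(1R,2R)-5-bromo-7-hydroxy-1,6-dimethyl-2-(prop-1-en-2-yl)-1,2,3,4-tetrahydronaphthalen-1-yl]propanoate
Product: 22 methyl 3-[(1R,2R)-5-ethenyl-7-hydroxy-1,6-dimethyl-2-(prop-1-en-2-yl)-1,2,3,4-tetrahydronaphthalen-1-yl]propanoate
Conditions: tributyl(vinyl)stannane, Pd2(dba)3 (2.5 mol%), P(t-Bu)3 (10 mol%), CsF, dioxane, 80 °C
Reagents that add atoms: tributyl(vinyl)stannane, C=C[Sn](CCCC)(CCCC)CCCC
Why: Stille coupling of the di-ortho-substituted aryl bromide, for which the bulky electron-rich phosphine promotes oxidative addition and fluoride activates tin under conditions that tolerate the free phenol and the ester.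

Step 13
Reactants: 22 methyl 3-[(1R,2R)-5-ethenyl-7-hydroxy-1,6-dimethyl-2-(prop-1-en-2-yl)-1,2,3,4-tetrahydronaphthalen-1-yl]propanoate
Product: 23 trigonochinene C, methyl 3-[(1R,2R,4aR)-5-ethenyl-4a-hydroperoxy-1,6-dimethyl-7-oxo-2-(prop-1-en-2-yl)-1,2,3,4,4a,7-hexahydronaphthalen-1-yl]propanoate
Conditions: O2, tetraphenylporphyrin (1 mol%), Cs2CO3 (0.2 equiv), CH2Cl2/MeOH, visible light, −20 °C; then AcOH
Reagents that add atoms: dioxygen, O=O
Why: Dearomatising photo-oxygenation of a para-alkylphenol, in which singlet oxygen adds across C8/C12 of the phenol(ate) and the adduct opens to the para-hydroperoxy dienone; attack at C8 should come from the face that lets ring B pass directly into a chair (anti to the pseudoaxial C7–H, syn to the C10 methyl), as in the oxygenation of estrone to its 10β-hydroperoxide, which gives the 8R configuration, while the catalytic base keeps the phenol far more reactive than the two alkenes.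

Compound list

1 | 2-methylcyclohex-2-en-1-one | CC1=CCCCC1=O | starting material
2 | bromomagnesium (3R)-2-methyl-3-(prop-1-en-2-yl)cyclohex-1-en-1-olate | Br[Mg]OC1=C(C)[C@@H](C(=C)C)CCC1 | intermediate (not isolated)
3 | trimethyl{[(3R)-2-methyl-3-(prop-1-en-2-yl)cyclohex-1-en-1-yl]oxy}silane | C[Si](C)(C)OC1=C(C)[C@@H](C(=C)C)CCC1 | intermediate
4 | lithium (3R)-2-methyl-3-(prop-1-en-2-yl)cyclohex-1-en-1-olate | [Li]OC1=C(C)[C@@H](C(=C)C)CCC1 | intermediate (not isolated)
5 | methyl 3-[(1R,6R)-1-methyl-2-oxo-6-(prop-1-en-2-yl)cyclohexyl]propanoate | O=C1CCC[C@H](C(=C)C)[C@@]1(C)CCC(=O)OC | intermediate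
6 | methyl 3-[(1R,6R)-1-methyl-2-oxo-6-(prop-1-en-2-yl)cyclohex-3-en-1-yl]propanoate | O=C1C=CC[C@H](C(=C)C)[C@@]1(C)CCC(=O)OC | intermediate
7 | methyl 3-[(1S,3R,4R,6S)-3-methyl-2-oxo-4-(prop-1-en-2-yl)-7-oxabicyclo[4.1.0]heptan-3-yl]propanoate | O=C1[C@H]2O[C@H]2C[C@H](C(=C)C)[C@@]1(C)CCC(=O)OC | intermediate
8 | methyl (4R,5R)-4-ethynyl-4-methyl-7-oxo-5-(prop-1-en-2-yl)heptanoate | O=CC[C@H](C(=C)C)[C@](C)(C#C)CCC(=O)OC | intermediate (not isolated)
9 | methyl (4R,5R)-4-ethynyl-7-hydroxy-4-methyl-5-(prop-1-en-2-yl)heptanoate | OCC[C@H](C(=C)C)[C@](C)(C#C)CCC(=O)OC | intermediate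
10 | methyl (4R,5R)-4-ethynyl-7-iodo-4-methyl-5-(prop-1-en-2-yl)heptanoate | ICC[C@H](C(=C)C)[C@](C)(C#C)CCC(=O)OC | intermediate
11 | 3,4-dibromofuran | Brc1cocc1Br | starting material
12 | 3-bromo-4-lithiofuran | [Li]c1cocc1Br | intermediate (not isolated)
13 | 3-bromo-4-methylfuran | Cc1cocc1Br | intermediate
14 | (3-bromo-4-methylfuran-2-yl)lithium | Cc1coc([Li])c1Br | intermediate (not isolated)
15 | 3-bromo-2-iodo-4-methylfuran | Cc1coc(I)c1Br | intermediate
16 | [(3R,4R)-4-ethynyl-7-methoxy-4-methyl-7-oxo-3-(prop-1-en-2-yl)heptyl]zinc iodide | I[Zn]CC[C@H](C(=C)C)[C@](C)(C#C)CCC(=O)OC | intermediate (not isolated)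
17 | methyl (4R,5R)-7-(3-bromo-4-methylfuran-2-yl)-4-ethynyl-4-methyl-5-(prop-1-en-2-yl)heptanoate | Cc1coc(CC[C@H](C(=C)C)[C@](C)(C#C)CCC(=O)OC)c1Br | intermediate
18 | (4R)-4-[(3R)-1-(3-bromo-4-methylfuran-2-yl)-4-methylpent-4-en-3-yl]-7-methoxy-4-methyl-7-oxohept-2-ynoic acid | Cc1coc(CC[C@H](C(=C)C)[C@](C)(C#CC(=O)O)CCC(=O)OC)c1Br | intermediate
19 | (1R,2R)-5-bromo-1-(3-methoxy-3-oxopropyl)-1,6-dimethyl-2-(prop-1-en-2-yl)-1,2,3,4-tetrahydro-7H-4a,7-epoxynaphthalene-8-carboxylic acid (either bridgehead diastereomer) | OC(=O)C1=C2[C@](C)(CCC(=O)OC)[C@@H](C(=C)C)CCC23OC1C(C)=C3Br | intermediate (not isolated)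
20 | (7R,8R)-4-bromo-2-hydroxy-8-(3-methoxy-3-oxopropyl)-3,8-dimethyl-7-(prop-1-en-2-yl)-5,6,7,8-tetrahydronaphthalene-1-carboxylic acid | Cc1c(O)c(C(=O)O)c2c(c1Br)CC[C@H](C(=C)C)[C@@]2(C)CCC(=O)OC | intermediate (not isolated)
21 | methyl 3-[(1R,2R)-5-bromo-7-hydroxy-1,6-dimethyl-2-(prop-1-en-2-yl)-1,2,3,4-tetrahydronaphthalen-1-yl]propanoate | Cc1c(O)cc2c(c1Br)CC[C@H](C(=C)C)[C@@]2(C)CCC(=O)OC | intermediate
22 | methyl 3-[(1R,2R)-5-ethenyl-7-hydroxy-1,6-dimethyl-2-(prop-1-en-2-yl)-1,2,3,4-tetrahydronaphthalen-1-yl]propanoate | C=Cc1c(C)c(O)cc2c1CC[C@H](C(=C)C)[C@@]2(C)CCC(=O)OC | intermediate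
23 | trigonochinene C, methyl 3-[(1R,2R,4aR)-5-ethenyl-4a-hydroperoxy-1,6-dimethyl-7-oxo-2-(prop-1-en-2-yl)-1,2,3,4,4a,7-hexahydronaphthalen-1-yl]propanoate | C=CC1=C(C)C(=O)C=C2[C@]1(OO)CC[C@H](C(=C)C)[C@@]2(C)CCC(=O)OC | target

Total step count: 13. Longest linear sequence: 11 (steps 1–6 and 9–13; the furan branch is steps 7–8).

Steps most likely to fail

Step 11. The cycloaddition joins two hindered termini (the bromine-flanked furan carbon C8 and C9 next to the quaternary C10), so it may be slow enough for thermal decarboxylation of the ynoic acid or retro-cycloaddition with loss of the bromoalkyne to compete. The fallback replaces thermal activation of the free acid by Lewis-acid activation of an ester at low temperature. It sets out from 18: allyl bromide and K2CO3 in DMF should give the allyl ynoate F1; Me2AlCl in CH2Cl2 (−40 → 0 °C) should promote the cycloaddition through the oxa-bridged allyl ester F2 (not isolated) and its opening to the allyl salicylate F3; Pd(PPh3)4 with morpholine removes the allyl group to give acid 20, which is decarboxylated with Ag2CO3/AcOH in DMSO as in step 11. The route is rejoined at 21.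

Step 13. Facial discrimination at C8 may be poor, because the chair-like approach is syn to the C10 methyl while the opposite face is sterically freer, and singlet oxygen may also attack the isopropenyl group in an ene reaction. The fallback sets out from 22 and switches from singlet to triplet oxygen: base-promoted autoxidation of the phenoxide (t-BuOK, O2, t-BuOH/THF, 0 °C), in which oxygen capture at the para carbon of the phenoxyl radical is reversible and isolated alkenes are inert, so the more stable chair hydroperoxide can accumulate. It comes back at 23 and makes no new compound.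

Step 1. Enantioselectivity may be insufficient for the addition of a branched alkenyl group to an α-substituted enone. The fallback replaces asymmetric catalysis by resolution. It sets out from 1: the same addition/silylation with achiral CuI catalysis should give the racemic silyl enol ether F4, which step 2 converts into the racemic keto ester F5 (single relative configuration); F5 is resolved by preparative chromatography on a cellulose-carbamate chiral phase (supercritical CO2/MeOH), and the (1R,6R) enantiomer is 5, where the route is rejoined.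

Further compounds

F1 | step 11 | 7-methyl 1-(prop-2-en-1-yl) (4R)-4-[(3R)-1-(3-bromo-4-methylfuran-2-yl)-4-methylpent-4-en-3-yl]-4-methylhept-2-ynedioate | Cc1coc(CC[C@H](C(=C)C)[C@](C)(C#CC(=O)OCC=C)CCC(=O)OC)c1Br
F2 | step 11 | prop-2-en-1-yl (1R,2R)-5-bromo-1-(3-methoxy-3-oxopropyl)-1,6-dimethyl-2-(prop-1-en-2-yl)-1,2,3,4-tetrahydro-7H-4a,7-epoxynaphthalene-8-carboxylate (either bridgehead diastereomer) | C=CCOC(=O)C1=C2[C@](C)(CCC(=O)OC)[C@@H](C(=C)C)CCC23OC1C(C)=C3Br
F3 | step 11 | prop-2-en-1-yl (7R,8R)-4-bromo-2-hydroxy-8-(3-methoxy-3-oxopropyl)-3,8-dimethyl-7-(prop-1-en-2-yl)-5,6,7,8-tetrahydronaphthalene-1-carboxylate | Cc1c(O)c(C(=O)OCC=C)c2c(c1Br)CC[C@H](C(=C)C)[C@@]2(C)CCC(=O)OC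
F0 | step 13 | none | none
F4 | step 1 | racemic trimethyl{[2-methyl-3-(prop-1-en-2-yl)cyclohex-1-en-1-yl]oxy}silane | C[Si](C)(C)OC1=C(C)C(C(=C)C)CCC1
F5 | step 1 | racemic methyl 3-[(1R*,6R*)-1-methyl-2-oxo-6-(prop-1-en-2-yl)cyclohexyl]propanoate | O=C1CCC[C@H](C(=C)C)[C@@]1(C)CCC(=O)OC.O=C1CCC[C@@H](C(=C)C)[C@]1(C)CCC(=O)OC
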